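(The constants are assumed, and the outcome is calculated.)

Divide the constant of the decay of second intermediate by the constant of its capture by open intermediate, and keep the ratio 0.0141 M as the even-split level, the [open intermediate] at which second intermediate goes equally to side product and to target.

    partner A + target → over-reaction product (k1 = 0.018 M⁻¹ s⁻¹)
    open intermediate + second intermediate → target (k2 = 0.056 M⁻¹ s⁻¹)
    substrate + partner B → open intermediate (k3 = 0.0036 M⁻¹ s⁻¹)
    second intermediate → side product (k4 = 7.9 × 10⁻⁴ s⁻¹)
    partner B + partner A → second intermediate (k5 = 0.014 M⁻¹ s⁻¹)

all flasks: substrate 0.050 M; partner B 0.200 M
- beta: partner A 0.0750 M; time 2.0 h; everything together in a closed stirred flask, run for 2.0 h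
- eta: partner A 0.0750 M; a single well-mixed tank run continuously and read at steady state, 20.0 h in it on average
- alpha: partner A 0.0750 M (fed, over 1.60 h); time 2.0 h; all but partner A at the start; partner A goes in evenly over 1.60 h, the run ends at 2.0 h
- gamma: partner A 0.0750 M; a single well-mixed tank run continuously and read at steady state, 2.0 h in it on average

- the stated concentrations are those of everything mixed, before any reaction; amounts are the same in each set-up
- the feed brings no volume worth counting
- run time (beta): 2.0 h

* the set-up with the highest amount of open intermediate at the outlet or at the end, in percent of the substrate put in ("none" if the first two lie within 2 percentage points) (beta / eta / alpha / gamma / none)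
* amount of open intermediate at the outlet or at the end, in percent of the substrate put in, beta
* amount of open intermediate at the outlet or at the end, in percent of the substrate put in, eta
* amount of open intermediate at the outlet or at the end, in percent of the substrate put in, alpha
* amount of open intermediate at the outlet or at the end, in percent of the substrate put in, gamma

Reckon eta, the long tank, by hand.

1. Note that a steady tank holds one [open intermediate], so the target channel (target, counted with the over-reaction product made from it) stands to side product as [open intermediate] stands to the level.

2. Take both charges off partner B, which leaves [partner B] at 0.0750 M, and divide the charged substrate by one plus the pseudo-first-order rate of substrate times the residence time, so that 0.0476 M of substrate is converted.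

3. Let the whole charge of partner A pass through second intermediate into the two channels, let converted substrate be open intermediate plus target channel, and solve the resulting quadratic with the level: [open intermediate] comes to 0.0124 M, or 24.9% of the substrate.

4. Test the weak link, the passage of partner A through second intermediate: step 3 leaves target standing, and partner A then divides between target and partner B in the ratio 0.602, which puts 0.0282 M into over-reaction product.

5. Reforge it: since that over-reaction eats the target it was reckoned from, damp the figure to 0.0141 M, half of it, and take this amount of partner A out of the channels, which leaves 0.0609 M in them. Partner B then stands at 0.0891 M, the converted substrate at 0.0479 M, and [open intermediate] at 0.0158 M. The ratio recomputed from these values, 0.261, returns 0.0155 M against the 0.0141 M assumed, so commit to 31.5% for eta and leave the other set-ups unreckoned.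

The forecast names beta as best, with 36%, 25.4%, 12% and 20.3% for beta, eta, alpha and gamma, from “rough hand estimates of the tank steady states and coarse stepping of the two timed runs”; its eta stands lower than my reckoning.

The simulation gives beta as best, with 39.6%, 32.4%, 23.2% and 23.8% in the same order.

Read eta's outlet against the level: 0.0162 M is 1.15 times it, so there the target channel leads side product by that factor. Then remove the decay of second intermediate from the two timed runs, and open intermediate in alpha minus that in beta moves from −16 percentage points to 2.1 points, so beta's lead over alpha rests in part on that decay.

Now take the neighbour of alpha with 0.085 M of substrate, all else as in alpha, where the level is 16.6% of the charge instead of 28.2%: the tank balance of step 5, carried roughly to this fed flask with everything converted, gives 0.0400 M, or 47.1%. The computed flask ends lower, at 41.6%.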